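**Questions asked.** Of the 5 questions below, the first two ask for orders at the outset, and such an order is read at one small fixed amount of target, the same in the runs compared, while the rate may still be changing with time.

| flask | substrate | coupling partner | free catalyst | time |
|---|---|---|---|---|
| alder | 0.600 M | 1.80 M | 0.0120 M |  |
| cedar | 0.300 M | 1.50 M | 0.0120 M |  |
| larch | 0.300 M | 1.80 M | 0.0120 M |  |
| birch | 0.600 M | 1.80 M | 0.0180 M |  |
| ash | 0.300 M | 0.900 M | 0.0120 M | 18 h |

- alder run (time / h: [target] / M): 0.72: 0.0084; 1.6: 0.0266; 3.6: 0.1041; 8.0: 0.2516; 18: 0.4721
- cedar run (time / h: [target] / M): 0.72: 0.0033; 1.6: 0.0201; 3.6: 0.0634; 8.0: 0.1526; 18: 0.2582
- larch run (time / h: [target] / M): 0.72: 0.0069; 1.6: 0.0205; 3.6: 0.0667; 8.0: 0.1590; 18: 0.2606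
- birch run (time / h: [target] / M): 0.72: 0.0090; 1.6: 0.0475; 3.6: 0.1537; 8.0: 0.3464; 18: 0.5569

(standard deviation of a reading: 0.002 M)

* reaction order in [free catalyst] at the outset, round the charge of the alder run, defined at two percent of the substrate turned into target
* reaction order in [substrate] at the outset, round the charge of the alder run, defined at two percent of the substrate turned into target (one fixed amount of target, the same in the runs compared)
* the cedar run starts with 0.300 M less of substrate and of coupling partner than the alder run, and with no target. Compared where both hold the same amount of substrate, once fifteen percent of what the cedar run was charged with has turned into target, is the cedar run faster, slower or alike (within a tenth)?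
* target in the ash run at 18 h, as a share of the substrate charged
* which of these the readings show (the second partner kills the catalyst / the catalyst rests as a dimer / the catalyst wakes slowly / an uncatalysed path runs beside / the substrate is lost by itself)

- Overall: substrate + coupling partner -> target, with free catalyst as catalyst.
- Constant volume, constant temperature.
- "The second partner" is coupling partner.
- An order is taken over about fifteen percent of the charge, up and down.

**Two times.** The alder run turns 1.40% of its substrate charge by 0.72 h and 4.43% by 1.6 h, so it runs faster in the second interval, the mark of an induction period, and these readings bracket the two-percent point. That point has two times: the time the flask took to reach it, and the time the same fraction would take at the rate holding there. Their ratio, read across these two alder readings, comes to 1.44; this ratio of time taken to time at the present rate, equal to the slope of ln target against ln time, is the lag stretch. The scatter of the first reading moves it by about 0.298.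

**Why it divides.** Where early target grows as a power of the charge and as the stretch power of time, a flask richer in that charge reaches the fixed amount of target sooner, earlier in its climb, so the order read there is the order that the power of the charge gives, divided by the stretch. Taking that power as one for the catalyst, the reckoning here gives a catalyst order of 0.694.

**Equal substrate.** The cedar chord from 1.6 h to 3.6 h and the alder chord from 8.0 h to 18 h span the compared points, and dividing the cedar chord rate by the alder chord rate gives 0.982, so this reckoning from the readings says alike.

**The forecast.** It gives catalyst order 0.6 (0.45 to 0.8), substrate order 0.35 (0.2 to 0.5), the cedar run slower, the ash run at 85% of its substrate charge (79% to 88%) and the choice that the catalyst wakes slowly, reasoning that “a faster run reaches that point earlier, with less catalyst awake”. Its catalyst order is lower than the one reckoned above, and on the cedar comparison it says slower where the reckoning above says alike.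

**The flask.** It gives catalyst order 0.63, substrate order 0.32, the cedar run alike, the ash run at 78.4% of its substrate charge and the choice that the catalyst wakes slowly.

    active catalyst + substrate → loaded catalyst + by-product (12.74 L mol⁻¹ h⁻¹)
    loaded catalyst + coupling partner → target + active catalyst (3.780 L mol⁻¹ h⁻¹)
    free catalyst → active catalyst (1.008 h⁻¹)

**Lag proven.** Round the alder charge, the slow conversion of free catalyst into active catalyst holds the catalyst order at 0.63, against 0.97 with that conversion taken away; multiplied by the stretch, the first becomes 0.907. The same multiplication lifts the substrate order from 0.32 to 0.455, and the flask without the lag gives 0.49.

The earlier runs and the new flask are simulated for an exercise, and the scatter is random.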